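Ring B is disconnected last: its C1'–C2' and C5'–C6' bonds are made in one operation by a Diels–Alder reaction between a 1-methoxy-3-silyloxybutadiene and an ethynyl group on chromone C2, followed by aromatisation. The feature exploited is the para relationship in ring B between C1' (bonded to C2) and the oxygen-bearing C4', which maps onto the diene polarity and onto an alkyne polarised through C2=C3 by the C4 carbonyl. The precursor is a 2-ethynyl-5,7-dimethoxychromone already carrying, at C8, the (R)-configured methyl 3-phenylpropanoate arm. That stereocentre is set at the outset by rhodium-catalysed asymmetric arylation of 5,7-dimethoxycoumarin, whose lactone oxygen becomes O1.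

Key step: step 7

Assumption: (R)-SEGPHOS is taken to deliver phenyl to the face of C4 that gives the (R) lactone, as it does for simpler coumarins; the configuration is to be confirmed at that stage and the antipodal ligand used if the sense is reversed.

Step 1
Reactants: 1 5,7-dimethoxycoumarin; 2 phenylboronic acid
Product: 3 (R)-5,7-dimethoxy-4-phenylchroman-2-one
Conditions: Rh(acac)(C2H4)2 (3 mol%), (R)-SEGPHOS (3.3 mol%), 2 (5 equiv), dioxane/H2O 10:1, 60 °C
Reagents that add atoms: none
Why: Hayashi–Miyaura rhodium-catalysed asymmetric 1,4-addition, in which the phenylrhodium species bound to the chiral bisphosphine inserts the C3=C4 bond of the coumarin on one enantioface and protonolysis of the rhodium enolate releases the lactone, so that the C4 stereocentre is set by the ligand.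

Step 2
Reactants: 3 (R)-5,7-dimethoxy-4-phenylchroman-2-one
Product: 5 methyl (3R)-3-(2-acetoxy-4,6-dimethoxyphenyl)-3-phenylpropanoate, via sodium phenoxide 4 (not isolated)
Conditions: NaOMe (1.05 equiv), THF, 0 °C; then Ac2O (1.5 equiv), 0 °C to rt
Reagents that add atoms: sodium methoxide, [Na+].[O-]C; acetic anhydride, CC(=O)OC(C)=O
Why: Lactone methanolysis (transesterification) followed by O-acetylation, in which methoxide opens the reactive aryl ester because the phenoxide is the weaker base and the acetate cap stops the phenol from reclosing, while the benzylic stereocentre, not being alpha to a carbonyl, is untouched.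

Step 3
Reactants: 5 methyl (3R)-3-(2-acetoxy-4,6-dimethoxyphenyl)-3-phenylpropanoate
Product: 7 methyl (3R)-3-(3-acetyl-2-hydroxy-4,6-dimethoxyphenyl)-3-phenylpropanoate, via difluoroboron chelate 6 (not isolated)
Conditions: BF3·OEt2 (3 equiv), ClCH2CH2Cl, 60 °C; then NaOAc, MeOH/H2O, 50 °C
Reagents that add atoms: none
Why: Fries rearrangement, in which boron trifluoride moves the acetyl group from oxygen to the only free ortho carbon, where the product is held as a six-membered boron chelate that favours ortho over para acylation (the para site lies between two methoxy groups) and keeps the phenol oxygen away from the side-chain ester, as is usual for acetates of phloroglucinol ethers.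

Step 4
Reactants: 7 methyl (3R)-3-(3-acetyl-2-hydroxy-4,6-dimethoxyphenyl)-3-phenylpropanoate; 8 methyl 2,2-dimethoxyacetate
Product: 10 methyl (3R)-3-[2-(dimethoxymethyl)-5,7-dimethoxy-4-oxo-4H-chromen-8-yl]-3-phenylpropanoate, via 1,3-diketone 9 (not isolated)
Conditions: NaH (3.5 equiv), 8 (2.5 equiv), THF, 0 to 60 °C; then HCl, MeOH, 60 °C
Reagents that add atoms: none
Why: Crossed Claisen condensation followed by acid-catalysed cyclodehydration, in which the more acidic methyl ketone is acylated by the activated dimethoxyacetate and the diketone is pulled forward as its enolate, after which the phenol adds to the distal carbonyl and loses water to give the pyranone, the hindered side-chain ester and the acetal surviving methanolic HCl.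

Step 5
Reactants: 10 methyl (3R)-3-[2-(dimethoxymethyl)-5,7-dimethoxy-4-oxo-4H-chromen-8-yl]-3-phenylpropanoate
Product: 11 methyl (3R)-3-(2-formyl-5,7-dimethoxy-4-oxo-4H-chromen-8-yl)-3-phenylpropanoate
Conditions: CF3CO2H/H2O 9:1, rt; toluene azeotrope
Reagents that add atoms: water, O
Why: Acid-catalysed acetal hydrolysis, which should unmask the aldehyde without touching the methyl ester, the aryl methyl ethers or the pyranone, and so reaches the aldehyde oxidation level without any oxidant.

Step 6
Reactants: 11 methyl (3R)-3-(2-formyl-5,7-dimethoxy-4-oxo-4H-chromen-8-yl)-3-phenylpropanoate; 12 dimethyl (1-diazo-2-oxopropyl)phosphonate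
Product: 13 methyl (3R)-3-(2-ethynyl-5,7-dimethoxy-4-oxo-4H-chromen-8-yl)-3-phenylpropanoate
Conditions: 12 (1.3 equiv), NaOMe (1.3 equiv), THF, –78 °C; then 11, –78 to 0 °C
Reagents that add atoms: none
Why: Seyferth–Gilbert homologation in its Ohira–Bestmann form, in which the diazomethylphosphonate anion, made beforehand with one equivalent of methoxide in the cold so that no free alkoxide meets the pyranone or the product, adds to the very electrophilic non-enolisable aldehyde, and the derived diazoalkene loses nitrogen and rearranges by 1,2-hydrogen shift to the terminal alkyne.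

Step 7
Reactants: 13 methyl (3R)-3-(2-ethynyl-5,7-dimethoxy-4-oxo-4H-chromen-8-yl)-3-phenylpropanoate; 14 Danishefsky diene, (E)-1-methoxy-3-(trimethylsilyloxy)buta-1,3-diene
Product: 16 methyl (3R)-3-[2-(4-hydroxyphenyl)-5,7-dimethoxy-4-oxo-4H-chromen-8-yl]-3-phenylpropanoate, via cyclohexadiene cycloadduct 15 (not isolated)
Conditions: 14 (4 equiv), toluene, 110 °C, sealed tube; then 1 M HCl, THF, rt
Reagents that add atoms: none
Why: Proposed new method: the ethynyl group on C2 is the far end of a vinylogous ynone (C≡C–C2=C3–C4=O), so its terminal carbon is the electron-poor site and should bond first to the unsubstituted, most nucleophilic CH2 terminus of the electron-rich diene, the methoxy-bearing terminus then closing onto the alkyne carbon attached to C2 in a concerted but asynchronous (4+2) cycloaddition that forms C5'–C6' and C1'–C2'. The closest known reaction type is the Diels–Alder reaction of 1-methoxy-3-silyloxybutadienes with ynones and propiolates followed by loss of methanol to give para-hydroxyaryl carbonyl compounds; what is new is an alkyne activated only through the pyranone double bond. Ring B is closed intermolecularly as a six-membered carbocycle by this cycloaddition, both sigma bonds being made in the same step, and the acid treatment then hydrolyses the silyl enol ether and eliminates methanol from 15, so that aromatisation makes the sequence irreversible. No stereocentre remains from the step: the methoxy-bearing sp3 carbon of 15 forms as a mixture and disappears on aromatisation, and the remote C8 side-chain centre has no pathway for epimerisation under neutral heating or dilute acid. The step needs para regiochemistry and chemoselectivity for the alkyne: the first follows from pairing the nucleophilic diene terminus with the electrophilic alkyne terminus (a stepwise Michael-type addition at that carbon followed by closure would lead to the same arene), and the second from the C2=C3 bond being trisubstituted, enol-ether-like and part of the pyranone conjugation, while the ester and aryl ethers are inert to the diene.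

Step 8
Reactants: 16 methyl (3R)-3-[2-(4-hydroxyphenyl)-5,7-dimethoxy-4-oxo-4H-chromen-8-yl]-3-phenylpropanoate
Product: 17 methyl (3R)-3-[5,7-dihydroxy-2-(4-hydroxyphenyl)-4-oxo-4H-chromen-8-yl]-3-phenylpropanoate
Conditions: BBr3 (6 equiv), CH2Cl2, –78 °C to rt; MeOH, 0 °C to rt; aq. NaHCO3
Reagents that add atoms: none
Why: Lewis-acid cleavage of aryl methyl ethers, in which BBr3 removes the C5 methyl group quickly through chelation to the C4 carbonyl and the C7 methyl group with excess reagent at room temperature as in standard flavone deprotections, while the acidic methanol quench should return any ester that has closed onto the new C7 hydroxyl to the open methyl ester and the stereocentre is not involved.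

Step 9
Reactants: 17 methyl (3R)-3-[5,7-dihydroxy-2-(4-hydroxyphenyl)-4-oxo-4H-chromen-8-yl]-3-phenylpropanoate
Product: 18 (3R)-3-[5,7-dihydroxy-2-(4-hydroxyphenyl)-4-oxo-4H-chromen-8-yl]-3-phenylpropanoic acid
Conditions: LiOH (5 equiv), THF/H2O, argon, 0 °C to rt; then 1 M HCl to pH 4, 0 °C, immediate extraction
Reagents that add atoms: lithium hydroxide, [Li+].[OH-]
Why: Saponification, in which aqueous LiOH hydrolyses the methyl ester (and would equally open a lactone formed with the C7 hydroxyl) with air excluded, and acidification only to about pH 4 in the cold should give the free acid without acid-catalysed closure onto the C7 hydroxyl.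

Compound list
1 | 5,7-dimethoxycoumarin (5,7-dimethoxy-2H-chromen-2-one) | O=c1ccc2c(OC)cc(OC)cc2o1 | starting material
2 | phenylboronic acid | OB(O)c1ccccc1 | starting material
3 | (R)-5,7-dimethoxy-4-phenylchroman-2-one | O=C1C[C@H](c2ccccc2)c2c(OC)cc(OC)cc2O1 | intermediate
4 | sodium 3,5-dimethoxy-2-[(1R)-3-methoxy-3-oxo-1-phenylpropyl]phenoxide | COC(=O)C[C@H](c1ccccc1)c1c(OC)cc(OC)cc1[O-].[Na+] | intermediate
5 | methyl (3R)-3-(2-acetoxy-4,6-dimethoxyphenyl)-3-phenylpropanoate | COC(=O)C[C@H](c1ccccc1)c1c(OC)cc(OC)cc1OC(C)=O | intermediate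
6 | difluoroboron chelate of 7, with BF2 bridging the phenol oxygen and the acetyl oxygen, (R) at the benzylic carbon | COC(=O)C[C@H](c1ccccc1)c1c(OC)cc(OC)c2c1O[B-](F)(F)[O+]=C2C | intermediate
7 | methyl (3R)-3-(3-acetyl-2-hydroxy-4,6-dimethoxyphenyl)-3-phenylpropanoate | COC(=O)C[C@H](c1ccccc1)c1c(OC)cc(OC)c(C(C)=O)c1O | intermediate
8 | methyl 2,2-dimethoxyacetate | COC(OC)C(=O)OC | starting material
9 | methyl (3R)-3-[3-(4,4-dimethoxy-3-oxobutanoyl)-2-hydroxy-4,6-dimethoxyphenyl]-3-phenylpropanoate | COC(=O)C[C@H](c1ccccc1)c1c(OC)cc(OC)c(C(=O)CC(=O)C(OC)OC)c1O | intermediate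
10 | methyl (3R)-3-[2-(dimethoxymethyl)-5,7-dimethoxy-4-oxo-4H-chromen-8-yl]-3-phenylpropanoate | COC(=O)C[C@H](c1ccccc1)c1c(OC)cc(OC)c2c(=O)cc(C(OC)OC)oc12 | intermediate
11 | methyl (3R)-3-(2-formyl-5,7-dimethoxy-4-oxo-4H-chromen-8-yl)-3-phenylpropanoate | COC(=O)C[C@H](c1ccccc1)c1c(OC)cc(OC)c2c(=O)cc(C=O)oc12 | intermediate
12 | dimethyl (1-diazo-2-oxopropyl)phosphonate | COP(=O)(OC)C(=[N+]=[N-])C(C)=O | starting material
13 | methyl (3R)-3-(2-ethynyl-5,7-dimethoxy-4-oxo-4H-chromen-8-yl)-3-phenylpropanoate | COC(=O)C[C@H](c1ccccc1)c1c(OC)cc(OC)c2c(=O)cc(C#C)oc12 | intermediate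
14 | Danishefsky diene, (E)-1-methoxy-3-(trimethylsilyloxy)buta-1,3-diene | CO/C=C/C(=C)O[Si](C)(C)C | starting material
15 | methyl (3R)-3-{5,7-dimethoxy-2-[6-methoxy-4-(trimethylsilyloxy)cyclohexa-1,4-dien-1-yl]-4-oxo-4H-chromen-8-yl}-3-phenylpropanoate, both epimers at the methoxy-bearing ring carbon | COC(=O)C[C@H](c1ccccc1)c1c(OC)cc(OC)c2c(=O)cc(C3=CCC(O[Si](C)(C)C)=CC3OC)oc12 | intermediate
16 | methyl (3R)-3-[2-(4-hydroxyphenyl)-5,7-dimethoxy-4-oxo-4H-chromen-8-yl]-3-phenylpropanoate | COC(=O)C[C@H](c1ccccc1)c1c(OC)cc(OC)c2c(=O)cc(-c3ccc(O)cc3)oc12 | intermediate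
17 | methyl (3R)-3-[5,7-dihydroxy-2-(4-hydroxyphenyl)-4-oxo-4H-chromen-8-yl]-3-phenylpropanoate | COC(=O)C[C@H](c1ccccc1)c1c(O)cc(O)c2c(=O)cc(-c3ccc(O)cc3)oc12 | intermediate
18 | (3R)-3-[5,7-dihydroxy-2-(4-hydroxyphenyl)-4-oxo-4H-chromen-8-yl]-3-phenylpropanoic acid | O=C(O)C[C@H](c1ccccc1)c1c(O)cc(O)c2c(=O)cc(-c3ccc(O)cc3)oc12 | target

Total step count: 9
Longest linear sequence: 9 steps (1 to 18)

Steps most likely to fail

1. Step 7 (the proposed new method). The alkyne is activated only through the pyranone double bond, so the cycloaddition may be slower than loss of the diene to silyl transfer, hydrolysis and self-condensation at 110 °C. The diene may also add as a nucleophile at C2 instead. A chelating Lewis acid would be a change of conditions only; the fallback gives up the cycloaddition and brings ring B in by known acylation chemistry. It sets out from 7. The phenol is acylated with 4-methoxybenzoyl chloride (pyridine, DMAP) to give methyl (3R)-3-[3-acetyl-4,6-dimethoxy-2-(4-methoxybenzoyloxy)phenyl]-3-phenylpropanoate F1. t-BuOK in THF then brings about the Baker–Venkataraman acyl shift to methyl (3R)-3-{2-hydroxy-4,6-dimethoxy-3-[3-(4-methoxyphenyl)-3-oxopropanoyl]phenyl}-3-phenylpropanoate F2. Catalytic H2SO4 in AcOH closes the pyranone to methyl (3R)-3-[5,7-dimethoxy-2-(4-methoxyphenyl)-4-oxo-4H-chromen-8-yl]-3-phenylpropanoate F3. BBr3 under the conditions of step 8, with enough reagent for three ethers, should then give 17, where the route is rejoined.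

2. Step 3. Three processes threaten it: reclosure of the lactone once the acetyl group has left oxygen, delivery of the acyl group to the para carbon, and erosion of enantiopurity by acid-promoted reversible cleavage of the aryl–CH bond on the very electron-rich ring. The fallback avoids hot Lewis acid and sets out from 3. NaOMe in THF/MeOH at 0 °C followed by a cold AcOH quench should give the free phenol methyl (3R)-3-(2-hydroxy-4,6-dimethoxyphenyl)-3-phenylpropanoate F4. Rieche formylation directed by the titanium phenoxide (Cl2CHOMe, TiCl4, CH2Cl2, –78 to 0 °C) should place the aldehyde ortho to the hydroxyl, giving methyl (3R)-3-(3-formyl-2-hydroxy-4,6-dimethoxyphenyl)-3-phenylpropanoate F5. MeMgBr (2.2 equiv, THF, –78 °C) adds to the aldehyde in preference to the ester to give methyl (3R)-3-[2-hydroxy-3-(1-hydroxyethyl)-4,6-dimethoxyphenyl]-3-phenylpropanoate F6 as a mixture of carbinol epimers. MnO2 in CH2Cl2 oxidises the benzylic alcohol to 7, where the route is rejoined.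

3. Step 6. The risk lies in base-induced side reactions of a very electrophilic pyranone: addition of methoxide or of the phosphonate anion at C2 with ring opening, and oligomerisation of the ethynylchromone, itself a Michael acceptor, once formed. The fallback carries the alkyne in as a silyl-protected three-carbon unit and sets out from 7. The sodium phenoxide (NaH, THF, 0 °C) is acylated with 3-[tri(propan-2-yl)silyl]prop-2-ynoyl chloride to give methyl (3R)-3-[3-acetyl-4,6-dimethoxy-2-({3-[tri(propan-2-yl)silyl]prop-2-ynoyl}oxy)phenyl]-3-phenylpropanoate F7. t-BuOK in THF at –20 °C effects the Baker–Venkataraman shift to methyl (3R)-3-[2-hydroxy-4,6-dimethoxy-3-{3-oxo-5-[tri(propan-2-yl)silyl]pent-4-ynoyl}phenyl]-3-phenylpropanoate F8. TsOH in MeCN closes the pyranone to methyl (3R)-3-[5,7-dimethoxy-4-oxo-2-{[tri(propan-2-yl)silyl]ethynyl}-4H-chromen-8-yl]-3-phenylpropanoate F9. Bu4NF buffered with AcOH in THF at 0 °C removes the silyl group to give 13, where the route is rejoined.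

Further compounds
F1 | step 7 | methyl (3R)-3-[3-acetyl-4,6-dimethoxy-2-(4-methoxybenzoyloxy)phenyl]-3-phenylpropanoate | COC(=O)C[C@H](c1ccccc1)c1c(OC)cc(OC)c(C(C)=O)c1OC(=O)c1ccc(OC)cc1
F2 | step 7 | methyl (3R)-3-{2-hydroxy-4,6-dimethoxy-3-[3-(4-methoxyphenyl)-3-oxopropanoyl]phenyl}-3-phenylpropanoate | COC(=O)C[C@H](c1ccccc1)c1c(OC)cc(OC)c(C(=O)CC(=O)c2ccc(OC)cc2)c1O
F3 | step 7 | methyl (3R)-3-[5,7-dimethoxy-2-(4-methoxyphenyl)-4-oxo-4H-chromen-8-yl]-3-phenylpropanoate | COC(=O)C[C@H](c1ccccc1)c1c(OC)cc(OC)c2c(=O)cc(-c3ccc(OC)cc3)oc12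
F4 | step 3 | methyl (3R)-3-(2-hydroxy-4,6-dimethoxyphenyl)-3-phenylpropanoate | COC(=O)C[C@H](c1ccccc1)c1c(OC)cc(OC)cc1O
F5 | step 3 | methyl (3R)-3-(3-formyl-2-hydroxy-4,6-dimethoxyphenyl)-3-phenylpropanoate | COC(=O)C[C@H](c1ccccc1)c1c(OC)cc(OC)c(C=O)c1O
F6 | step 3 | methyl (3R)-3-[2-hydroxy-3-(1-hydroxyethyl)-4,6-dimethoxyphenyl]-3-phenylpropanoate, both epimers at the carbinol carbon | COC(=O)C[C@H](c1ccccc1)c1c(OC)cc(OC)c(C(C)O)c1O
F7 | step 6 | methyl (3R)-3-[3-acetyl-4,6-dimethoxy-2-({3-[tri(propan-2-yl)silyl]prop-2-ynoyl}oxy)phenyl]-3-phenylpropanoate | COC(=O)C[C@H](c1ccccc1)c1c(OC)cc(OC)c(C(C)=O)c1OC(=O)C#C[Si](C(C)C)(C(C)C)C(C)C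
F8 | step 6 | methyl (3R)-3-[2-hydroxy-4,6-dimethoxy-3-{3-oxo-5-[tri(propan-2-yl)silyl]pent-4-ynoyl}phenyl]-3-phenylpropanoate | COC(=O)C[C@H](c1ccccc1)c1c(OC)cc(OC)c(C(=O)CC(=O)C#C[Si](C(C)C)(C(C)C)C(C)C)c1O
F9 | step 6 | methyl (3R)-3-[5,7-dimethoxy-4-oxo-2-{[tri(propan-2-yl)silyl]ethynyl}-4H-chromen-8-yl]-3-phenylpropanoate | COC(=O)C[C@H](c1ccccc1)c1c(OC)cc(OC)c2c(=O)cc(C#C[Si](C(C)C)(C(C)C)C(C)C)oc12
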